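**Retrosynthetic overview**

1. Atom labels: ring A = C1 (carries the exocyclic =CH2), C2, C3 (OH), C4 (Br), C5 (Me2), C6 (spiro); ring B = C6, C7, C8, C9 (Me, OH), C10 (Cl), C11.
2. The strategy rests on ring B: its oxygen at C9 with chlorine on the neighbouring C10, 1,4 to the spiro carbon C6, is a 4,4-disubstituted cyclohexanone with an α-chlorine. Cutting C9–CH3 (Grignard) and C10–Cl (enolate chlorination) leaves the spiro enone C9(=O)–C10=C11.
3. Enone ⇒ ring-A aldehyde (CHO = C11 on C6) + methyl vinyl ketone: Michael bond C6–C7, then aldol condensation C10=C11. Ring B is formed last and C6 is set there.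
4. Ring A (formed first) ⇒ type II carbonyl-ene closure of C2–C3 in an acyclic (S)-α-bromo aldehyde. This gives the C1 methylene and the cis C3–OH/C4–Br pair; C4–Br comes from an enamine-catalysed bromination.
5. Acyclic chain ⇒ Ireland–Claisen rearrangement (C5–C6 bond) of prenyl 3-methylbut-3-enoate.

Key step: step 11

Remark 1: compounds 6–10 are racemic at C6 and 11–15 are pairs of C6 epimers with fixed C4; this is harmless because C6 becomes planar in dienolate 17.
Remark 2: the (2R,5R)-catalyst in step 6 is assumed to give the (S)-bromide (bromination of the E-enamine anti to the flanking phenyl group); if the sense is opposite, the enantiomeric catalyst is used.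

**Route**

Step 1
Reactants: 1 3-methylbut-3-enoic acid; 2 3-methylbut-2-en-1-ol
Product: 3 3-methylbut-2-en-1-yl 3-methylbut-3-enoate
Conditions: DCC, DMAP (cat.), CH2Cl2, 0 °C → rt
Reagents that add atoms: none
Why: Steglich esterification joins the two C5 units; a DMAP-induced shift of the alkene into conjugation would be harmless, since both ester isomers give the same dienolate in step 2.

Step 2
Reactants: 3 3-methylbut-2-en-1-yl 3-methylbut-3-enoate
Product: 6 3,3-dimethyl-2-(prop-1-en-2-yl)pent-4-en-1-ol (racemic), via silyl ketene acetal 4 (not isolated), via trimethylsilyl ester 5 (not isolated)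
Conditions: LDA, THF, −78 °C; TMSCl, −78 °C → rt; then LiAlH4, 0 °C → rt
Reagents that add atoms: none
Why: Ireland–Claisen rearrangement: the O-silylated ester dienolate undergoes the chair-like [3,3] shift at room temperature and forms the congested C5–C6 bond (ester α-carbon to the dimethyl-substituted allyl terminus), and LiAlH4 reduces the silyl ester in the same flask; the mixture is kept below about 40 °C so that the 1,5-diene does not undergo Cope rearrangement.

Step 3
Reactants: 6 3,3-dimethyl-2-(prop-1-en-2-yl)pent-4-en-1-ol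
Product: 7 1-({[3,3-dimethyl-2-(prop-1-en-2-yl)pent-4-en-1-yl]oxy}methyl)-4-methoxybenzene (racemic)
Conditions: NaH, PMBCl, Bu4NI (cat.), THF/DMF, 0 °C → rt
Reagents that add atoms: 4-methoxybenzyl chloride, COc1ccc(CCl)cc1
Why: Williamson ether synthesis; the PMB ether should survive borane, Dess–Martin, enamine and Me2AlCl conditions and can later be removed oxidatively beside a silyl ether.

Step 4
Reactants: 7 PMB ether
Product: 9 4-{[(4-methoxybenzyl)oxy]methyl}-3,3,5-trimethylhex-5-en-1-ol (racemic), via alkylborane 8 (not isolated)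
Conditions: Sia2BH (from BH3·THF and 2-methylbut-2-ene), THF, 0 °C; then NaOH, H2O2, 0 °C → rt
Reagents that add atoms: hydrogen peroxide, OO
Why: Hydroboration–oxidation: the bulky dialkylborane should add anti-Markovnikov to the monosubstituted vinyl group much faster than to the 1,1-disubstituted isopropenyl group, whose allylic carbon is in addition fully branched.

Step 5
Reactants: 9 primary alcohol
Product: 10 4-{[(4-methoxybenzyl)oxy]methyl}-3,3,5-trimethylhex-5-enal (racemic)
Conditions: DMP, CH2Cl2, 0 °C → rt
Reagents that add atoms: none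
Why: Dess–Martin oxidation of the primary alcohol stops at the aldehyde under neutral conditions.

Step 6
Reactants: 10 aldehyde
Product: 11 (2S)-2-bromo-4-{[(4-methoxybenzyl)oxy]methyl}-3,3,5-trimethylhex-5-enal (both C4 epimers)
Conditions: (2R,5R)-2,5-diphenylpyrrolidine (20 mol%), 4,4-dibromo-2,6-di-tert-butylcyclohexa-2,5-dienone, PhCO2H (cat.), H2O, CH2Cl2/pentane, −40 → −24 °C; used crude
Reagents that add atoms: 4,4-dibromo-2,6-di-tert-butylcyclohexa-2,5-dien-1-one, O=C1C(C(C)(C)C)=CC(Br)(Br)C=C1C(C)(C)C
Why: Enamine-catalysed asymmetric α-bromination of an aldehyde: the E-enamine of the C2-symmetric amine should be brominated on the face away from the flanking phenyl group, setting the ring C4 stereocentre (S) under catalyst control for both C6 epimers, and the neopentyl position slows enolisation of the product.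

Step 7
Reactants: 11 (S)-α-bromo aldehyde
Product: 12 (1R,2S)-2-bromo-4-{[(4-methoxybenzyl)oxy]methyl}-3,3-dimethyl-5-methylidenecyclohexan-1-ol (both C4 epimers; cis bromohydrin)
Conditions: Me2AlCl, CH2Cl2, −78 → −40 °C
Reagents that add atoms: none
Why: Type II carbonyl-ene cyclisation promoted by Me2AlCl: the alkene terminus C2 attacks the aluminium-bound aldehyde while a methyl hydrogen passes to oxygen, closing ring A through a chair and leaving the C1 exocyclic methylene; with C4–Br equatorial and antiperiplanar to the forming C2–C3 bond (polar Felkin–Anh) and the C–O bond axial, as the hydrogen transfer requires, the new C3 stereocentre should be cis to bromine (3R).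

Step 8
Reactants: 12 cis bromohydrin
Product: 13 tert-butyl{[(1R,2S)-2-bromo-4-{[(4-methoxybenzyl)oxy]methyl}-3,3-dimethyl-5-methylidenecyclohexyl]oxy}dimethylsilane (both C4 epimers)
Conditions: TBSOTf, 2,6-lutidine, CH2Cl2, −78 → 0 °C
Reagents that add atoms: tert-butyldimethylsilyl triflate, CC(C)(C)[Si](C)(C)OS(=O)(=O)C(F)(F)F
Why: Silylation with the reactive triflate protects the hindered secondary C3–OH, so that the base in step 11 meets no free hydroxyl and C11 can be oxidised alone.

Step 9
Reactants: 13 bis-ether
Product: 14 [(3S,4R)-3-bromo-4-{[tert-butyl(dimethyl)silyl]oxy}-2,2-dimethyl-6-methylidenecyclohexyl]methanol (both C1 epimers)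
Conditions: DDQ, CH2Cl2/pH 7 buffer, 0 °C → rt
Reagents that add atoms: none
Why: Oxidative PMB cleavage (benzylic hydride abstraction by DDQ, then hydrolysis of the oxocarbenium ion) frees the primary alcohol and should leave silyl ether, bromide and alkene untouched.

Step 10
Reactants: 14 primary alcohol
Product: 15 (3S,4R)-3-bromo-4-{[tert-butyl(dimethyl)silyl]oxy}-2,2-dimethyl-6-methylidenecyclohexane-1-carbaldehyde (both C1 epimers)
Conditions: DMP, NaHCO3, CH2Cl2, 0 °C; used directly
Reagents that add atoms: none
Why: Buffered Dess–Martin oxidation gives the β,γ-unsaturated aldehyde without base, so the exocyclic alkene should not move into conjugation.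

Step 11
Reactants: 15 ring-A aldehyde; 16 but-3-en-2-one (methyl vinyl ketone)
Product: 20 (3R,4S,6S)-4-bromo-3-{[tert-butyl(dimethyl)silyl]oxy}-5,5-dimethyl-1-methylidenespiro[5.5]undec-10-en-9-one, via potassium dienolate 17 (not isolated), via keto aldehyde 18 (not isolated), via aldol 19 (not isolated)
Conditions: t-BuOK (0.2 equiv), THF, −40 °C, slow addition of 16, → −10 °C; then KOH (cat.), MeOH, 0 °C → rt
Reagents that add atoms: none
Why: Catalytic t-BuOK removes the doubly activated C6–H of either epimer of 15 to give the same planar exocyclic dienolate 17, whose α-carbon C6 adds to the enone terminus (C7) while the adduct enolate is protonated by fresh 15, so that keto aldehyde 18 keeps the C1 methylene out of conjugation; KOH/MeOH then enolises the methyl ketone toward C10, which adds to the now non-enolisable neopentyl aldehyde C11 to give aldol 19, and E1cB loss of water sets the C10=C11 double bond. The closest known reactions are the Robinson spiroannulation of α-branched cycloalkanecarbaldehydes with methyl vinyl ketone and the deconjugative α-alkylation of cyclogeranyl-type dienolates. Ring B closes by a 6-(enolexo)-exo-trig aldol addition. The only new stereocentre, C6, is controlled by ring A: in the dienolate the C4–Br bond can sit axial with the C3 silyloxy group equatorial, so the face of C6 syn to these cis substituents is shielded through its 1,3-relationship to bromine and the enone should enter from the other face, placing C7 trans and C11 cis to bromine (6S). The step needs α- rather than γ-attack of the dienolate and this facial preference; the first is the kinetic preference of metal dienolates (largest coefficient at C6) and is made irreversible by the aldol closure, the second rests on the ring-A substituents as described. The aprotic, cold Michael stage with only a substoichiometric amount of base should also keep the C4 bromide from E2 or 1,3-elimination and leave the C3 silyl ether in place.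

Step 12
Reactants: 20 spiro enone
Product: 22 (3R,4S,6S)-4-bromo-10-chloro-3-{[tert-butyl(dimethyl)silyl]oxy}-5,5-dimethyl-1-methylidenespiro[5.5]undecan-9-one (C10 epimers), via lithium enolate 21 (not isolated)
Conditions: L-Selectride, THF, −78 °C; then added to NCS, THF, −78 → −20 °C
Reagents that add atoms: N-chlorosuccinimide, O=C1CCC(=O)N1Cl
Why: Conjugate reduction of the β-unsubstituted enone by the hindered borohydride (hydride to C11) gives the C9–C10 enolate regiospecifically, and electrophilic chlorination of this enolate by NCS places chlorine on C10; the neopentyl bromide, silyl ether and isolated alkene should not react at −78 °C.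

Step 13
Reactants: 22 α-chloro ketone (C10 epimers)
Product: 23 (3R,4S,6S,10S)-4-bromo-10-chloro-3-{[tert-butyl(dimethyl)silyl]oxy}-5,5-dimethyl-1-methylidenespiro[5.5]undecan-9-one
Conditions: LiCl, DMF, rt → 40 °C
Reagents that add atoms: lithium chloride, [Li+].[Cl-]
Why: Degenerate SN2 chloride exchange at the activated α-keto carbon (epimerisation of an α-halo ketone) should equilibrate C10 toward the equatorial chloride cis to C5, because the other epimer places chlorine 1,3-diaxial to C1 in the ring-B chair that keeps the bulky C5 equatorial; this fixes 10S.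

Step 14
Reactants: 23 equatorial α-chloro ketone
Product: 24 (3R,4S,6S,9R,10S)-4-bromo-10-chloro-3-{[tert-butyl(dimethyl)silyl]oxy}-5,5,9-trimethyl-1-methylidenespiro[5.5]undecan-9-ol
Conditions: MeMgBr, Et2O/THF, −78 → −40 °C; cold NH4Cl quench
Reagents that add atoms: methylmagnesium bromide, C[Mg]Br
Why: Grignard addition to an α-chloro cyclohexanone: methyl should attack C9 from the equatorial direction, on the face opposite the C10 chlorine (the usual course for 2-chlorocyclohexanones, giving the cis chlorohydrin), so the hydroxyl ends axial and cis to chlorine (9R), and the cold quench avoids rearrangement of the magnesium alkoxide.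

Step 15
Reactants: 24 silyl ether
Product: 25 (3R,4S,6S,9R,10S)-4-bromo-10-chloro-5,5,9-trimethyl-1-methylidenespiro[5.5]undecane-3,9-diol (CNP0121782.1)
Conditions: TBAF, AcOH, THF, 0 °C → rt
Reagents that add atoms: none
Why: Fluoride-mediated desilylation, buffered with acetic acid so that no free alkoxide sits beside the halides, releases the C3 alcohol and should give the target unchanged at all five stereocentres.

**Compound list**

1 | 3-methylbut-3-enoic acid | C=C(C)CC(=O)O | starting material
2 | 3-methylbut-2-en-1-ol (prenol) | CC(C)=CCO | starting material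
3 | 3-methylbut-2-en-1-yl 3-methylbut-3-enoate | C=C(C)CC(=O)OCC=C(C)C | intermediate
4 | trimethyl{[3-methyl-1-(3-methylbut-2-en-1-yloxy)buta-1,3-dien-1-yl]oxy}silane (silyl ketene acetal, not isolated) | C=C(C)C=C(OCC=C(C)C)O[Si](C)(C)C | intermediate
5 | trimethylsilyl 3,3-dimethyl-2-(prop-1-en-2-yl)pent-4-enoate (racemic, not isolated) | C=C(C)C(C(=O)O[Si](C)(C)C)C(C)(C)C=C | intermediate
6 | 3,3-dimethyl-2-(prop-1-en-2-yl)pent-4-en-1-ol (racemic) | C=C(C)C(CO)C(C)(C)C=C | intermediate
7 | 1-({[3,3-dimethyl-2-(prop-1-en-2-yl)pent-4-en-1-yl]oxy}methyl)-4-methoxybenzene (racemic) | C=C(C)C(COCc1ccc(OC)cc1)C(C)(C)C=C | intermediate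
8 | {4-[(4-methoxybenzyloxy)methyl]-3,3,5-trimethylhex-5-en-1-yl}bis(3-methylbutan-2-yl)borane (not isolated) | C=C(C)C(COCc1ccc(OC)cc1)C(C)(C)CCB(C(C)C(C)C)C(C)C(C)C | intermediate
9 | 4-{[(4-methoxybenzyl)oxy]methyl}-3,3,5-trimethylhex-5-en-1-ol (racemic) | C=C(C)C(COCc1ccc(OC)cc1)C(C)(C)CCO | intermediate
10 | 4-{[(4-methoxybenzyl)oxy]methyl}-3,3,5-trimethylhex-5-enal (racemic) | C=C(C)C(COCc1ccc(OC)cc1)C(C)(C)CC=O | intermediate
11 | (2S)-2-bromo-4-{[(4-methoxybenzyl)oxy]methyl}-3,3,5-trimethylhex-5-enal (both C4 epimers) | C=C(C)C(COCc1ccc(OC)cc1)C(C)(C)[C@H](Br)C=O | intermediate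
12 | (1R,2S)-2-bromo-4-{[(4-methoxybenzyl)oxy]methyl}-3,3-dimethyl-5-methylidenecyclohexan-1-ol (both C4 epimers) | C=C1C[C@@H](O)[C@@H](Br)C(C)(C)C1COCc1ccc(OC)cc1 | intermediate
13 | tert-butyl{[(1R,2S)-2-bromo-4-{[(4-methoxybenzyl)oxy]methyl}-3,3-dimethyl-5-methylidenecyclohexyl]oxy}dimethylsilane (both C4 epimers) | C=C1C[C@@H](O[Si](C)(C)C(C)(C)C)[C@@H](Br)C(C)(C)C1COCc1ccc(OC)cc1 | intermediate
14 | [(3S,4R)-3-bromo-4-{[tert-butyl(dimethyl)silyl]oxy}-2,2-dimethyl-6-methylidenecyclohexyl]methanol (both C1 epimers) | C=C1C[C@@H](O[Si](C)(C)C(C)(C)C)[C@@H](Br)C(C)(C)C1CO | intermediate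
15 | (3S,4R)-3-bromo-4-{[tert-butyl(dimethyl)silyl]oxy}-2,2-dimethyl-6-methylidenecyclohexane-1-carbaldehyde (both C1 epimers) | C=C1C[C@@H](O[Si](C)(C)C(C)(C)C)[C@@H](Br)C(C)(C)C1C=O | intermediate
16 | but-3-en-2-one (methyl vinyl ketone) | C=CC(C)=O | starting material
17 | potassium dienolate of 15 (not isolated) | C=C1C[C@@H](O[Si](C)(C)C(C)(C)C)[C@@H](Br)C(C)(C)C1=C[O-].[K+] | intermediate
18 | (1S,3S,4R)-3-bromo-4-{[tert-butyl(dimethyl)silyl]oxy}-2,2-dimethyl-6-methylidene-1-(3-oxobutyl)cyclohexane-1-carbaldehyde (not isolated) | C=C1C[C@@H](O[Si](C)(C)C(C)(C)C)[C@@H](Br)C(C)(C)[C@]1(C=O)CCC(C)=O | intermediate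
19 | (3R,4S,6S)-4-bromo-3-{[tert-butyl(dimethyl)silyl]oxy}-11-hydroxy-5,5-dimethyl-1-methylidenespiro[5.5]undecan-9-one (C11 epimers, not isolated) | C=C1C[C@@H](O[Si](C)(C)C(C)(C)C)[C@@H](Br)C(C)(C)[C@]12CCC(=O)CC2O | intermediate
20 | (3R,4S,6S)-4-bromo-3-{[tert-butyl(dimethyl)silyl]oxy}-5,5-dimethyl-1-methylidenespiro[5.5]undec-10-en-9-one | C=C1C[C@@H](O[Si](C)(C)C(C)(C)C)[C@@H](Br)C(C)(C)[C@]12CCC(=O)C=C2 | intermediate
21 | lithium C9–C10 enolate of the reduced enone (not isolated) | C=C1C[C@@H](O[Si](C)(C)C(C)(C)C)[C@@H](Br)C(C)(C)[C@]12CCC([O-])=CC2.[Li+] | intermediate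
22 | (3R,4S,6S)-4-bromo-10-chloro-3-{[tert-butyl(dimethyl)silyl]oxy}-5,5-dimethyl-1-methylidenespiro[5.5]undecan-9-one (C10 epimers) | C=C1C[C@@H](O[Si](C)(C)C(C)(C)C)[C@@H](Br)C(C)(C)[C@]12CCC(=O)C(Cl)C2 | intermediate
23 | (3R,4S,6S,10S)-4-bromo-10-chloro-3-{[tert-butyl(dimethyl)silyl]oxy}-5,5-dimethyl-1-methylidenespiro[5.5]undecan-9-one | C=C1C[C@@H](O[Si](C)(C)C(C)(C)C)[C@@H](Br)C(C)(C)[C@]12CCC(=O)[C@@H](Cl)C2 | intermediate
24 | (3R,4S,6S,9R,10S)-4-bromo-10-chloro-3-{[tert-butyl(dimethyl)silyl]oxy}-5,5,9-trimethyl-1-methylidenespiro[5.5]undecan-9-ol | C=C1C[C@@H](O[Si](C)(C)C(C)(C)C)[C@@H](Br)C(C)(C)[C@]12CC[C@@](C)(O)[C@@H](Cl)C2 | intermediate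
25 | (3R,4S,6S,9R,10S)-4-bromo-10-chloro-5,5,9-trimethyl-1-methylidenespiro[5.5]undecane-3,9-diol (CNP0121782.1) | C=C1C[C@@H](O)[C@@H](Br)C(C)(C)[C@]12CC[C@@](C)(O)[C@@H](Cl)C2 | target

(Spiro locants follow the atom labels of the overview.)

**Step count**

Total: 15 steps. Longest linear sequence: 15 steps (1/2 → 25); 16 enters at step 11.

**Steps most likely to fail**

Step 11 (key step). What may go wrong: the dienolate may attack through its unhindered exocyclic γ-carbon instead of the congested C6, or anionic oligomerisation of the enone may outrun the slow addition at C6. Fallback: the C6–C7 bond is made by alkylation instead of conjugate addition. Setting out from 15, KHMDS (1.05 equiv) in THF/DMPU at −78 °C gives dienolate 17, which is alkylated with 2-(2-iodoethyl)-2-methyl-1,3-dioxolane (−78 → 0 °C) to the dioxolane aldehyde F1; alkyl halides take such dienolates at the α-carbon irreversibly. Mild hydrolysis (PPTS, wet acetone) unmasks the ketone and the route is rejoined at keto aldehyde 18, which is closed with KOH/MeOH to 20 as in step 11.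

Step 7. What may go wrong: loss of facial control at C3 during the ring closure (the two C6 epimers need not pass through the same chair), giving trans bromohydrin, with some erosion at C4 if the aluminium-bound bromo aldehyde enolises. Fallback: C3 is set by ketone reduction instead of by the C–C bond formation. Setting out from 11, the closure is run as before, and the mixture of 12 and its C3 epimer, the trans bromohydrin F2, is oxidised (DMP, NaHCO3, CH2Cl2, 0 °C) to the α-bromo ketone F3. This is reduced at once with DIBAL-H (CH2Cl2, −78 °C); hydride delivery anti to the C4–Br bond of an α-bromo ketone flanked by a quaternary carbon should give the cis bromohydrin, and the route is rejoined at 12.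

Step 12. What may go wrong: 1,2-reduction of the carbonyl because the β-carbon C11 is neopentylic, or incomplete or double chlorination of the boron-containing enolate mixture. Fallback: the enolate equivalent is made by catalytic 1,4-hydrosilylation and isolated. Setting out from 20, Et3SiH with [RhCl(PPh3)3] (cat.) in toluene should give the triethylsilyl enol ether F4 (C9–O–Si, C9=C10); NCS in THF at 0 °C chlorinates C10 and the route is rejoined at 22.

**Further compounds**

F1 | step 11 | (1S,3S,4R)-3-bromo-4-{[tert-butyl(dimethyl)silyl]oxy}-2,2-dimethyl-6-methylidene-1-[2-(2-methyl-1,3-dioxolan-2-yl)ethyl]cyclohexane-1-carbaldehyde | C=C1C[C@@H](O[Si](C)(C)C(C)(C)C)[C@@H](Br)C(C)(C)[C@]1(C=O)CCC2(C)OCCO2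
F2 | step 7 | (1S,2S)-2-bromo-4-{[(4-methoxybenzyl)oxy]methyl}-3,3-dimethyl-5-methylidenecyclohexan-1-ol (trans bromohydrin, both C4 epimers) | C=C1C[C@H](O)[C@@H](Br)C(C)(C)C1COCc1ccc(OC)cc1
F3 | step 7 | (2S)-2-bromo-4-{[(4-methoxybenzyl)oxy]methyl}-3,3-dimethyl-5-methylidenecyclohexan-1-one (both C4 epimers) | C=C1CC(=O)[C@@H](Br)C(C)(C)C1COCc1ccc(OC)cc1
F4 | step 12 | (3R,4S,6S)-4-bromo-3-{[tert-butyl(dimethyl)silyl]oxy}-5,5-dimethyl-1-methylidene-9-[(triethylsilyl)oxy]spiro[5.5]undec-9-ene | C=C1C[C@@H](O[Si](C)(C)C(C)(C)C)[C@@H](Br)C(C)(C)[C@]12CCC(O[Si](CC)(CC)CC)=CC2
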